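Readings and results are simulated with constants of no real substance, and the scatter is random.

If the second catalyst did nothing, alder and ash would read alike in target, yet at 2.50 h they read 5 % and 14 %, a gap of 9 percentage points, far wider than the scatter of 1.5 points. So drop that zero. Here is the quick number. Both runs charged 0.75 M of partner, less than the 3.00 M of Wednesday's, so take nothing from them on what more partner does.

| flask | starting material | partner | free catalyst | second catalyst | temperature | remark | time |
|---|---|---|---|---|---|---|---|
| alder | 0.34 M | 0.75 M | 0.41 mM | 10 mM | 40 °C | run made earlier |  |
| ash | 0.50 M | 0.75 M | 0.41 mM | 20 mM | 40 °C | run made earlier |  |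
| Wednesday's | 0.50 M | 3.00 M | 0.41 mM | 10 mM | 10 °C |  | 4.0 h |
| Saturday's | 0.50 M | 0.750 M | 0.41 mM | 10 mM | 40 °C |  | 4.0 h |

- alder (time / h: target / %, starting material / %): 0.200: 0, 83; 0.333: 0, 77; 0.417: 0, 72; 0.667: 4, 60; 1.00: 0, 45; 1.50: 2, 31; 2.50: 5, 14
- ash (time / h: target / %, starting material / %): 0.133: 0, 89; 0.333: 1, 77; 0.667: 0, 62; 1.00: 3, 44; 1.33: 8, 38; 2.00: 10, 20; 2.50: 14, 17

(readings scatter by 1.5 percentage points)

- the flask that ends with the higher amount of target, in percent of the starting material charged, or "neither" when 2 percentage points or less lies between them (Wednesday's / Saturday's / neither)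
- final target, as a percentage of the starting material charged, in Wednesday's
- final target, as a percentage of the starting material charged, in Saturday's

- a reading or a percentage of target counts all its forms, free or not
- the earlier runs do not show what temperature does; that part of a forecast is a guess

Read the starting material first. Alder and ash leave 14 % and 17 % at the same time despite different charges and second catalyst, so treat its loss as pseudo-first-order, reading 0.748 h⁻¹. Target lags, so something stands between. Count exposure, the fraction of starting material spent, summed over the hours: 1.37 h by the last readings. Pool both runs and let target scale with second catalyst. That gives 0.0463 h⁻¹, the handover rate: target made per hour of exposure at 10 mM of second catalyst.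

Saturday's matches the runs in partner and temperature, and its exposure by 4.0 h is 2.73 h, so my number is 12.6 %. The forecast says 11 %, a little lower than mine, and 2 % for Wednesday's, on the guess that cooling “probably costs about tenfold on each step”. I have no reckoning for Wednesday's, since the runs test neither its partner nor its temperature. The forecast picks Saturday's; commit to that.

Saturday's ended at 13.4 % and Wednesday's at 1.65 %, so the flask with more is Saturday's.

    starting material + partner → uncatalysed product (k = 1.50 × 10⁻⁴ M⁻¹ s⁻¹, Ea = 78.0 kJ mol⁻¹)
    starting material + free catalyst → free catalyst + intermediate (k = 0.270 M⁻¹ s⁻¹, Ea = 61.0 kJ mol⁻¹)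
    partner + second catalyst + intermediate → second catalyst + target (k = 0.00570 M⁻² s⁻¹, Ea = 50.0 kJ mol⁻¹)
    crystals ⇌ target, rate k4*(cs4 - [target]) while solid is left; crystals form when [target] > cs4 (solubility = 0.190 M, k = 0.00510 s⁻¹)
    (constants at 40 °C)

Saturday's also holds 42.9 % of uncatalysed product at 4.00 h, a species not among the readings. Divide its target by the exposure and the handover rate comes back as 0.0491 h⁻¹, beside 0.0463 h⁻¹ from the runs. Now scale it to the neighbour flask, like Saturday's but with 0.040 M of second catalyst: it gives 50.6 %. That flask ended lower, at 32.6 % of target with 19.2 % of intermediate.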